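## Structural features

The target is a cyclopent-3-ene in which all three sp3 ring carbons carry oxygen. C1 is a fully substituted carbinol carbon that also bears the undecanoyl group (a ketone with an unbranched decyl chain). C2 and C5 flank it, each carries an acetoxy group, and each is allylic to the C3=C4 double bond. The three stereocentres are contiguous (C2–C1–C5): the two acetoxy groups are cis to each other and to the acyl group, and the tertiary hydroxyl lies on the opposite face. A mirror plane through C1 and the midpoint of C3=C4 makes the compound meso, (1r,2R,5S), so no absolute stereocontrol is needed. The fragile parts are the two allylic acetates (ionisation, SN2′ displacement, hydrolysis or migration under base), the tertiary α-hydroxy ketone (α-ketol shift, base-induced cleavage) and the isolated ring alkene. The real difficulty is the congested C1, which must receive two different oxygenated groups with a defined orientation towards both neighbours. Counted from C1, the ring shows C1 between an oxygenated C5 and a C2 that adjoins the C3=C4 alkene; with C2 as a ketone this is the 4-hydroxy-5-substituted cyclopent-2-enone array that the rearrangement of a 2-furylcarbinol builds, and the key step exploits this pattern.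

## Logic of the disconnections

**15 to 13.** The side-chain C=O is traced back to a C=CH2 bond. A ketone on C1 could not survive the enolate oxidation and hydride reduction needed on the ring, whereas the alkene is inert to both. The demand is that ozone cleaves the exocyclic 1,1-disubstituted alkene and spares C3=C4; the cleavage is therefore placed last, when C3=C4 carries two electron-withdrawing allylic acetoxy groups.

**13 to 12 to 11.** The two ester C–O bonds are cut to give the meso triol 12, and the C5 oxygen is then distinguished as a silyl ether in 11. Acetates would not pass the earlier base and hydride steps. The demand is that acetylation stops at the two secondary hydroxyls and leaves the tertiary C1 hydroxyl free.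

**11 to 10.** The C2–H bond is cut, returning the C2 carbinol to the ketone of an enone. This removes one stereocentre. The forward step needs 1,2-selective hydride addition from the face opposite the C1 side chain.

**10 to 8 (through 9).** The C1–O bond is cut, so the quaternary centre becomes a C–H that is α to the C2 ketone and allylic to the side chain. Because 9 is planar at C1, the configuration of C1 in 8 is irrelevant and only C5 has to carry stereochemical information. The forward step needs oxygen transfer at C1 anti to the C5 silyloxy group, not at the vinyl terminus, and an enolate that does not expel the C5 oxygen.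

**8 to 7.** The O–Si bond is cut. The silyl group is needed only to remove the acidic O–H, to make the C5 oxygen a poor leaving group and to block one face.

**7 to 6.** The C1–C5 bond and the C5–OH bond are cut and the C2 oxygen is rejoined to C5, which unfolds the cyclopentenone into a furan carrying the side chain on a carbinol carbon. The furan supplies C2–C5 with the C2 oxygen already in place, and the ring and two stereocentres come from a flat aromatic compound in one step. The demand is that the cation formed from 6 is hydrated at the remote furan carbon and closes through the oxygen-bearing pentadienyl system, not through the side-chain alkene.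

**6 to 3 and 4 (through 5).** The bond between the carbinol carbon and the furan carbon is cut. This gives an aryl anion and an enal; the forward step needs 1,2-addition to the enal, not 1,4-addition.

**3 to 1 and 2.** The C=CH2 bond is cut. The forward step is a single α-methylenation of an aldehyde with one α-methylene group.

## Other disconnections considered

**Alternative 1:**
- **Cut:** the C1–C(acyl) bond and the C2–O bond together, treating the acyl group and the cis C2 oxygen as a β-hydroxy ketone stored in an isoxazoline.
- **Forward key step:** undecanenitrile oxide A1, generated in the flask, would add across the enone alkene of 4-(tert-butyldimethylsilyloxy)cyclopent-2-enone A2 on the face away from the silyloxy group, giving the cis-fused isoxazoline A3. Hydroxylation at the ring-fusion carbon (C1), β-elimination of the silyloxy group to create C3=C4, 1,2-reduction at C5, reductive N–O cleavage and diacetylation would follow.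
- **In favour:** the union is convergent and brings in the whole side chain at the right oxidation level. Suprafacial addition fixes the acyl/C2–O cis relationship, and the cis ring fusion forces the later C1 hydroxyl onto the correct face, a firmer control element at C1 than the face selection of step 5. The ketone stays masked as C=N, so no two alkenes have to be told apart at the end; on this point the plan is better than the chosen one.
- **Against:** the orientation of nitrile oxide addition to a cyclic enone is not dependably one-sided, and the dipole dimerises. The carbanion needed at C1 has the isoxazoline oxygen on C2 as a β leaving group, so retro-Michael opening would compete; in the chosen plan the corresponding elimination from 9 would have to create a cyclopentadienone. The N–O cleavage must spare C3=C4 and two allylic C–O bonds, and it releases a β-hydroxy ketone with a quaternary α-carbon that can open by retro-aldol.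
- **Comparison:** structurally it maps onto the acyl group more directly. Mechanistically it replaces a ring-forming electrocyclisation by a cycloaddition onto a purchased ring. In step count it is equal or slightly better (about seven operations against nine) and it is more convergent, but its late stages combine three base- or reduction-sensitive functions where the chosen plan has one delicate final step.

**Alternative 2:**
- **Cut:** both ring bonds of C1 (C1–C2 and C1–C5).
- **Forward key step:** the enediolate of 1-hydroxydodecan-2-one A4 would add through its hydroxylated carbon to one formyl group of malealdehyde A5, enolise again at the same carbon and close onto the second formyl group. The product is the triol ketone A6, which is the target without its acetyl groups and would need only the diacetylation of step 8.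
- **In favour:** two or three operations in all, by far the best step economy of the four plans, and a cut that matches the mirror symmetry of the target. On both points it is better than the chosen plan.
- **Against:** A5 is a hydrate-forming, polymerisable ene-dial that can isomerise to the trans form (which cannot cyclise) and can accept the nucleophile in conjugate fashion. Three stereocentres arise in one pot with nothing to select the wanted meso isomer over the other meso isomer and the racemic trans-diol. The first adduct can dehydrate before the second aldol, and A4 can self-condense.
- **Comparison:** the mechanism is reversible aldol chemistry without a stereochemical anchor. The chosen plan spends about seven more steps, but each stereocentre is set by an identifiable element (conrotation, attack anti to a silyloxy group, hydride anti to the side chain). Its brevity makes it worth an exploratory trial, not a route to rely on.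

**Alternative 3:**
- **Cut:** the C2–O and C5–O bonds at once.
- **Forward key step:** [4+2] photooxygenation across the ring diene of 6-decylfulvene A7 would give the bicyclic endoperoxide A8. Low-temperature reduction of the O–O bond, diacetylation, dihydroxylation of the exocyclic alkene anti to the two acetoxy groups and oxidation of the secondary side-chain carbinol would complete the target.
- **In favour:** both secondary C–O bonds and their cis relationship come from one suprafacial event, which is better than the chosen plan, where C5 and C2 are set in separate steps. The diene is one condensation away from commodity chemicals. About six operations are needed, also better. Osmylation anti to both allylic acetoxy groups would place the C1 hydroxyl trans, as required.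
- **Against:** A8 belongs to a class of peroxides that rearrange well below room temperature and would have to be reduced as it forms. A7, a monosubstituted fulvene, dimerises and polymerises readily. The derived diol and diacetate have doubly allylic C–O bonds that ionise easily. The dihydroxylation must select the exocyclic alkene over the ring alkene when both carry the same two allylic acetoxy groups, so the alkene-differentiation problem equals that of step 9 and is not better. The last oxidation must stop at an α-hydroxy ketone.
- **Comparison:** structurally it adds oxygen to a preformed carbocycle, whereas the chosen plan makes ring and oxygenation together from furan. Both key steps are pericyclic, but the peroxide is far less robust than enone 7. It is shorter by about three steps.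

Key step: step 3

Assumption: the target is the meso isomer defined by its SMILES, so every chiral intermediate is made as a racemate and its SMILES shows one enantiomer; ring atoms are numbered as in the target (C1 side-chain carbon, C2 and C5 oxygenated, C3=C4 alkene) even where a systematic name numbers differently.

Check of the structures: carbon counts and configurations were verified (1 plus 2 gives a C13 enal; the 1-decylvinyl group of 13 gives the C11 acyl group of 15 on cleavage; 7 is the trans isomer; 15 is meso). No correction was needed and 6 is kept as the precursor.

## Route

Step 1
Reactants: 1 dodecanal; 2 formaldehyde (37% aqueous solution)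
Product: 3 2-methylidenedodecanal
Conditions: 37% aq. HCHO (1.2 equiv), pyrrolidine (10 mol %), EtCO2H (10 mol %), i-PrOH, 45 °C
Reagents that add atoms: none
Why: Amine/acid-catalysed Mannich condensation (α-methylenation of an aldehyde): the enamine of 1 adds to the iminium ion of 2 and the Mannich base eliminates pyrrolidine; an aldehyde with one α-methylene group can be methylenated only once and no stereocentre is formed.

Step 2
Reactants: 4 furan; 3 2-methylidenedodecanal
Product: 6 1-(furan-2-yl)-2-methylidenedodecan-1-ol (racemic), via 2-furyllithium 5 (not isolated)
Conditions: 4 (1.3 equiv), n-BuLi (1.15 equiv), THF, 0 °C; then 3, −78 → 0 °C; H2O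
Reagents that add atoms: none
Why: α-Lithiation of furan followed by 1,2-addition of the hard organolithium to the enal carbonyl at low temperature; the new carbinol centre is racemic and is erased in step 3, and the acid-sensitive product should be used without storage.

Step 3
Reactants: 6 1-(furan-2-yl)-2-methylidenedodecan-1-ol
Product: 7 trans-5-(dodec-1-en-2-yl)-4-hydroxycyclopent-2-en-1-one (racemic)
Conditions: Dy(OTf)3 (10 mol %), t-BuOH/H2O (5:1), 80 °C
Reagents that add atoms: water, O
Why: The Lewis acid ionises the furylic, allylic carbinol of 6 to a cation spread over the side-chain allyl unit and the furan; water adds at the remote furan carbon (C5), the resulting 2-alkylidene-5-hydroxy-2,5-dihydrofuran opens, and a 1-hydroxypentadienyl cation spanning C1 to C5 results. The closest known reaction type is the Piancatelli rearrangement of 2-furylcarbinols, a relative of the Nazarov cyclisation. The single ring is closed by thermal conrotatory 4π electrocyclisation of this cation, which forms the C1–C5 bond; proton loss from the C2 oxygen then gives the enone. The two new stereocentres C1 and C5 are set together: the cation reacts with the dodecenyl group and the C5 hydroxyl both pointing outward, and conrotation turns them to opposite faces, so the trans isomer should form as a racemate. The step needs hydration at furan C5 and closure through the oxygen-stabilised pentadienyl cation, not allylic transposition to the primary alcohol or Friedel–Crafts-type closure of the side-chain alkene onto furan C3. Water addition at the allyl termini is reversible and returns the same cation, whereas the electrocyclisation is irreversible, and closure onto furan C3 would give up the aromatic ring and the oxocarbenium stabilisation. The nearly neutral medium and a stop at full conversion should keep the doubly activated C1–H of 7 from isomerising.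

Step 4
Reactants: 7 trans-5-(dodec-1-en-2-yl)-4-hydroxycyclopent-2-en-1-one
Product: 8 trans-4-[(tert-butyldimethylsilyl)oxy]-5-(dodec-1-en-2-yl)cyclopent-2-en-1-one (racemic)
Conditions: TBSCl (1.2 equiv), imidazole (2 equiv), CH2Cl2, 0 °C
Reagents that add atoms: tert-butyldimethylsilyl chloride (TBSCl), CC(C)(C)[Si](C)(C)Cl
Why: Standard silylation of a secondary allylic alcohol; the weak base and low temperature should avoid enolisation at C1, and the silyl ether removes the acidic O–H, makes the C5 oxygen a poor leaving group and supplies the bulky group that blocks one face in step 5.

Step 5
Reactants: 8 trans-4-[(tert-butyldimethylsilyl)oxy]-5-(dodec-1-en-2-yl)cyclopent-2-en-1-one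
Product: 10 4-[(tert-butyldimethylsilyl)oxy]-5-(dodec-1-en-2-yl)-5-hydroxycyclopent-2-en-1-one (5-hydroxyl trans to 4-silyloxy; racemic), via sodium dienolate 9 (not isolated)
Conditions: NaN(SiMe3)2 (1.1 equiv), THF, −78 °C; then 2-(phenylsulfonyl)-3-phenyloxaziridine (1.3 equiv), −78 °C; AcOH quench at −78 °C
Reagents that add atoms: 2-(phenylsulfonyl)-3-phenyloxaziridine, O=S(=O)(c1ccccc1)N1OC1c1ccccc1
Why: Enolate α-hydroxylation with an N-sulfonyloxaziridine (Davis oxidation): the base removes the C1–H that is both α to the ketone and allylic, which erases C1, and the oxidant should transfer oxygen to the enolate α-carbon from the face anti to the neighbouring C5 silyloxy group, giving C1–OH trans to C5–OSi; loss of silanolate from 9 is disfavoured because it would create a cyclopentadienone.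

Step 6
Reactants: 10 4-[(tert-butyldimethylsilyl)oxy]-5-(dodec-1-en-2-yl)-5-hydroxycyclopent-2-en-1-one
Product: 11 5-[(tert-butyldimethylsilyl)oxy]-1-(dodec-1-en-2-yl)cyclopent-3-ene-1,2-diol (C2 hydroxyl and C5 silyloxy cis to each other and to the dodecenyl group, C1 hydroxyl on the other face; racemic)
Conditions: NaBH4 (1.0 equiv), CeCl3·7H2O (1.1 equiv), MeOH, −78 → −40 °C
Reagents that add atoms: none
Why: Luche reduction gives 1,2-reduction of the enone; hydride should reach C2 from the face that carries only the small C1 hydroxyl, anti to the branched dodecenyl group on C1 and the silyloxy group on C5, so the new C2 hydroxyl is cis to the C5 oxygen and trans to the C1 hydroxyl.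

Step 7
Reactants: 11 5-[(tert-butyldimethylsilyl)oxy]-1-(dodec-1-en-2-yl)cyclopent-3-ene-1,2-diol
Product: 12 (1r,2R,5S)-1-(dodec-1-en-2-yl)cyclopent-3-ene-1,2,5-triol (meso)
Conditions: Bu4NF (1.2 equiv), THF, 0 °C → rt
Reagents that add atoms: none
Why: Fluoride-induced cleavage of the silyl ether; the substrate has no base-labile group, no stereocentre is touched and the product becomes meso.

Step 8
Reactants: 12 (1r,2R,5S)-1-(dodec-1-en-2-yl)cyclopent-3-ene-1,2,5-triol
Product: 13 (1r,2R,5S)-1-(dodec-1-en-2-yl)-1-hydroxycyclopent-3-ene-2,5-diyl diacetate (meso)
Conditions: Ac2O (2.5 equiv), pyridine, DMAP (5 mol %), CH2Cl2, 0 °C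
Reagents that add atoms: acetic anhydride, CC(=O)OC(C)=O
Why: Site-selective acylation: the two equivalent secondary allylic hydroxyls should be acetylated at 0 °C while the tertiary C1 hydroxyl, flanked by two substituted carbons, reacts far more slowly; the symmetry of 12 removes any regiochemical question.

Step 9
Reactants: 13 (1r,2R,5S)-1-(dodec-1-en-2-yl)-1-hydroxycyclopent-3-ene-2,5-diyl diacetate
Product: 15 (1r,2R,5S)-1-hydroxy-1-undecanoylcyclopent-3-ene-2,5-diyl diacetate (target; meso), via secondary ozonide 14 (not isolated)
Conditions: O3/O2 (dilute stream), CH2Cl2, −78 °C, Sudan Red 7B (trace, endpoint indicator); then PPh3, −78 °C → rt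
Reagents that add atoms: ozone, [O-][O+]=O
Why: Ozonolysis with reductive work-up: electrophilic ozone should add first to the 1,1-dialkyl alkene, because C3=C4 is deactivated by two allylic acetoxy groups; the indicator dye marks the point at which to stop, and PPh3 reduces the ozonide to the ketone and formaldehyde without touching a stereocentre.

## Compound list

1 | dodecanal | CCCCCCCCCCCC=O | starting material
2 | formaldehyde (37% aqueous solution) | C=O | starting material
3 | 2-methylidenedodecanal | CCCCCCCCCCC(=C)C=O | intermediate
4 | furan | c1ccoc1 | starting material
5 | 2-furyllithium | [Li]c1ccco1 | intermediate (not isolated)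
6 | 1-(furan-2-yl)-2-methylidenedodecan-1-ol (racemic) | CCCCCCCCCCC(=C)[C@@H](O)c1ccco1 | intermediate
7 | trans-5-(dodec-1-en-2-yl)-4-hydroxycyclopent-2-en-1-one (racemic) | CCCCCCCCCCC(=C)[C@@H]1C(=O)C=C[C@H]1O | intermediate
8 | trans-4-[(tert-butyldimethylsilyl)oxy]-5-(dodec-1-en-2-yl)cyclopent-2-en-1-one (racemic) | CCCCCCCCCCC(=C)[C@@H]1C(=O)C=C[C@H]1O[Si](C)(C)C(C)(C)C | intermediate
9 | sodium 3-[(tert-butyldimethylsilyl)oxy]-2-(dodec-1-en-2-yl)cyclopenta-1,4-dien-1-olate (racemic) | CCCCCCCCCCC(=C)C1=C([O-])C=C[C@H]1O[Si](C)(C)C(C)(C)C.[Na+] | intermediate (not isolated)
10 | 4-[(tert-butyldimethylsilyl)oxy]-5-(dodec-1-en-2-yl)-5-hydroxycyclopent-2-en-1-one, 5-hydroxyl trans to 4-silyloxy (racemic) | CCCCCCCCCCC(=C)[C@@]1(O)C(=O)C=C[C@H]1O[Si](C)(C)C(C)(C)C | intermediate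
11 | 5-[(tert-butyldimethylsilyl)oxy]-1-(dodec-1-en-2-yl)cyclopent-3-ene-1,2-diol, C2–OH and C5–OSi cis to each other and to the dodecenyl group, C1–OH on the other face (racemic) | CCCCCCCCCCC(=C)[C@@]1(O)[C@@H](O)C=C[C@H]1O[Si](C)(C)C(C)(C)C | intermediate
12 | (1r,2R,5S)-1-(dodec-1-en-2-yl)cyclopent-3-ene-1,2,5-triol (meso) | CCCCCCCCCCC(=C)[C@@]1(O)[C@@H](O)C=C[C@H]1O | intermediate
13 | (1r,2R,5S)-1-(dodec-1-en-2-yl)-1-hydroxycyclopent-3-ene-2,5-diyl diacetate (meso) | CCCCCCCCCCC(=C)[C@@]1(O)[C@@H](OC(C)=O)C=C[C@H]1OC(C)=O | intermediate
14 | 3-decyl-3-[2,5-diacetoxy-1-hydroxycyclopent-3-en-1-yl]-1,2,4-trioxolane (ring configuration as in 13; racemic at the trioxolane carbon) | CCCCCCCCCCC1(OCOO1)[C@@]2(O)[C@@H](OC(C)=O)C=C[C@H]2OC(C)=O | intermediate (not isolated)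
15 | (1r,2R,5S)-1-hydroxy-1-undecanoylcyclopent-3-ene-2,5-diyl diacetate (meso) | CCCCCCCCCCC(=O)[C@@]1(O)[C@@H](OC(C)=O)C=C[C@H]1OC(C)=O | target

## Step count and least certain steps

Total step count: 9. Longest linear sequence: 9 steps (1 to 15); 2 and 4 each enter in one step.

**Step 3 (key step).**
- Risk: the furyl-allyl cation may be diverted before hydration at the furan (allylic transposition, oligomerisation of the electron-rich furan, Friedel–Crafts-type closure onto furan C3). The product may also isomerise on prolonged heating (migration of the exocyclic alkene into conjugation, or shift to the 2-substituted 4-hydroxycyclopentenone). Both arise because the alkenyl group adds a second cationic terminus and a doubly activated C1–H.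
- Fallback, from 6 back to the route at 10:
  - Buffered oxidation (NBS, NaHCO3, THF/H2O, 0 °C; Achmatowicz rearrangement) should give 2-(dodec-1-en-2-yl)-6-hydroxy-2H-pyran-3(6H)-one F1.
  - Et3N in DMF should open the lactol to the 4-oxo-enal, enolise it toward the hydroxylated carbon and close it by intramolecular aldol addition to 5-(dodec-1-en-2-yl)-4,5-dihydroxycyclopent-2-en-1-one F2, from which the isomer with trans hydroxyls is taken.
  - TBSCl/imidazole at the secondary hydroxyl then gives 10.
  - This replaces the cationic electrocyclisation by an oxidative ring expansion and an aldol ring contraction and bypasses steps 4 and 5. Its own weak point is the unsecured diastereoselectivity of the aldol closure, which is why it is held in reserve.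

**Step 5.**
- Risk: expulsion of the C5 silyloxy group from the enolate, oxygen transfer to the terminus of the extended dienolate instead of C1, or poor facial discrimination at the planar C1.
- Fallback, from 8 back to 10 (Rubottom oxidation):
  - TMSOTf/Et3N (CH2Cl2, 0 °C) should give 3-[(tert-butyldimethylsilyl)oxy]-2-(dodec-1-en-2-yl)-1-[(trimethylsilyl)oxy]cyclopenta-1,4-diene F3 without building up a free enolate.
  - Dimethyldioxirane at −78 °C should epoxidise the electron-rich enol ether bond anti to the silyloxy group to 4-[(tert-butyldimethylsilyl)oxy]-5-(dodec-1-en-2-yl)-1-[(trimethylsilyl)oxy]-6-oxabicyclo[3.1.0]hex-2-ene F4.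
  - F4 should collapse to 10 on work-up with dilute citric acid.

**Step 6.**
- Risk: erosion of facial selectivity if the cerium-bound C1 hydroxyl does not leave the lower face open, or competing conjugate reduction.
- Fallback, from 10 back to 11 with no new compound (F0): Me4NBH(OAc)3 in MeCN/AcOH at −20 °C. The C1 hydroxyl exchanges onto boron and hydride is delivered intramolecularly to C2 from the face of the C1 oxygen, giving the same trans-1,2-diol by hydroxyl-directed delivery instead of steric approach control.

**Step 9.**
- Risk: insufficient discrimination between the two alkenes, leading to cleavage of the ring. A cyclopentene double bond is intrinsically more reactive toward ozone than an acyclic 1,1-disubstituted alkene and is held back here only by its two allylic acetoxy groups.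
- Fallback, from 13 back to 15:
  - OsO4 (cat.)/N-methylmorpholine N-oxide in acetone/H2O. Osmylation responds more strongly than ozone to allylic electron-withdrawing groups and to the hindered faces of the cis-disubstituted ring alkene, so it should dihydroxylate the side-chain alkene to 1-(1,2-dihydroxydodecan-2-yl)-1-hydroxycyclopent-3-ene-2,5-diyl diacetate F5.
  - NaIO4 (1.1 equiv, THF/pH 7 buffer, 0 °C) should then cleave the primary–tertiary glycol much faster than the encumbered ditertiary one and give 15.

## Further compounds

F1 | step 3 | 2-(dodec-1-en-2-yl)-6-hydroxy-2H-pyran-3(6H)-one (mixture of anomers, racemic) | CCCCCCCCCCC(=C)C1OC(O)C=CC1=O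
F2 | step 3 | 5-(dodec-1-en-2-yl)-4,5-dihydroxycyclopent-2-en-1-one, hydroxyls trans (racemic) | CCCCCCCCCCC(=C)[C@@]1(O)C(=O)C=C[C@H]1O
F3 | step 5 | 3-[(tert-butyldimethylsilyl)oxy]-2-(dodec-1-en-2-yl)-1-[(trimethylsilyl)oxy]cyclopenta-1,4-diene (racemic) | CCCCCCCCCCC(=C)C1=C(O[Si](C)(C)C)C=C[C@H]1O[Si](C)(C)C(C)(C)C
F4 | step 5 | 4-[(tert-butyldimethylsilyl)oxy]-5-(dodec-1-en-2-yl)-1-[(trimethylsilyl)oxy]-6-oxabicyclo[3.1.0]hex-2-ene, epoxide oxygen anti to the C4 silyloxy group (racemic) | CCCCCCCCCCC(=C)[C@@]12O[C@]1(O[Si](C)(C)C)C=C[C@H]2O[Si](C)(C)C(C)(C)C
F0 | step 6 | none | none
F5 | step 9 | 1-(1,2-dihydroxydodecan-2-yl)-1-hydroxycyclopent-3-ene-2,5-diyl diacetate (ring configuration as in 13; racemate) | CCCCCCCCCCC(O)(CO)[C@@]1(O)[C@@H](OC(C)=O)C=C[C@H]1OC(C)=O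
A1 | alternative 1 | undecanenitrile oxide | CCCCCCCCCCC#[N+][O-]
A2 | alternative 1 | 4-(tert-butyldimethylsilyloxy)cyclopent-2-enone (racemic) | O=C1C=CC(O[Si](C)(C)C(C)(C)C)C1
A3 | alternative 1 | 3-decyl-6-(tert-butyldimethylsilyloxy)-3a,5,6,6a-tetrahydro-4H-cyclopenta[d]isoxazol-4-one (cis-fused, silyloxy anti, racemic) | CCCCCCCCCCC1=NO[C@H]2[C@@H]1C(=O)C[C@@H]2O[Si](C)(C)C(C)(C)C
A4 | alternative 2 | 1-hydroxydodecan-2-one | CCCCCCCCCCC(=O)CO
A5 | alternative 2 | malealdehyde ((Z)-but-2-enedial) | O=C/C=C\C=O
A6 | alternative 2 | 1-[(1r,2R,5S)-1,2,5-trihydroxycyclopent-3-en-1-yl]undecan-1-one (meso) | CCCCCCCCCCC(=O)[C@@]1(O)[C@@H](O)C=C[C@H]1O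
A7 | alternative 3 | 6-decylfulvene (5-undecylidenecyclopenta-1,3-diene) | CCCCCCCCCCC=C1C=CC=C1
A8 | alternative 3 | 7-undecylidene-2,3-dioxabicyclo[2.2.1]hept-5-ene (racemic) | CCCCCCCCCC/C=C1/[C@@H](O2)C=C[C@H]1O2
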